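Retrosynthesis: the four phenols are unmasked last (MOM ethers); ring C is then cut in one stroke at O1–C8a and C4–C4a, giving a ring A aryne (C4a≡C8a) and a ring B (S)-β-hydroxy N-methoxy-N-methylamide (Weinreb amide) that already holds O1–C2–C3–C4.
Enabling feature: in ring A the neighbouring carbons C8a and C4a carry an ether oxygen and an acyl carbon, C4a is flanked by the C5 oxygen and the C6 prenyl group is para to C8a; this is the pattern a 3-alkoxyaryne gives when it takes up an O-nucleophile and an acyl electrophile, and in ring C O1 and C4 are 1,3-related through C2.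
Forward, ring A partner: resorcinol, MOM ethers, C-prenylation between them, C–H borylation/oxidation meta to both, carbamate-directed ortho-silylation, triflate.
Forward, ring B partner: methyl 5-bromo-2,4-dihydroxybenzoate, MOM ethers, Stille prenylation, Claisen condensation, asymmetric transfer hydrogenation.
Rings A and B are bought as benzene rings; ring C is the only ring made and arises in the aryne annulation, followed by acid removal of the MOM groups.
Stereochemistry: C2 (S) is set by catalyst-controlled reduction of the aryl ketone, and its C–O bond is never broken afterwards.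

Key step: step 12

Remark: the SMILES is read as the (2S)-flavanone with C2 as its only stereocentre; methyl 5-bromo-2,4-dihydroxybenzoate, tributyl(3-methylbut-2-en-1-yl)stannane and N-methoxy-N-methylacetamide are taken as purchasable.

Step 1
Reactants: 1 resorcinol
Product: 2 1,3-bis(methoxymethoxy)benzene
Conditions: MOMCl, iPr2NEt, CH2Cl2, 0 °C to rt
Reagents that add atoms: chloromethyl methyl ether, COCCl
Why: Double O-alkylation of the phenols (MOM protection) is standard and gives ethers that later direct metalation and survive base, fluoride and hydride.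

Step 2
Reactants: 2 1,3-bis(methoxymethoxy)benzene
Product: 4 1,3-bis(methoxymethoxy)-2-(3-methylbut-2-en-1-yl)benzene, via aryllithium 3 (not isolated)
Conditions: n-BuLi, THF, 0 °C; CuBr·SMe2 (10 mol %), prenyl bromide, −78 °C to rt
Reagents that add atoms: 1-bromo-3-methylbut-2-ene, CC(C)=CCBr; n-butyllithium, [Li]CCCC (lithium of intermediate 3 only)
Why: Directed ortho-metalation takes place at C2 between the two OMOM groups, and copper-mediated allylation of the aryllithium with prenyl bromide should give the linear prenyl arene.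

Step 3
Reactants: 4 1,3-bis(methoxymethoxy)-2-(3-methylbut-2-en-1-yl)benzene
Product: 6 3,5-bis(methoxymethoxy)-4-(3-methylbut-2-en-1-yl)phenol, via arylboronate 5 (not isolated)
Conditions: B2pin2, [Ir(OMe)(cod)]2 (1.5 mol %), 4,4'-di-tert-butyl-2,2'-bipyridine (3 mol %), THF, 80 °C; then aq. NaOH, H2O2, 0 °C
Reagents that add atoms: hydrogen peroxide, OO (the phenol oxygen); bis(pinacolato)diboron, CC1(C)OB(OC1(C)C)B1OC(C)(C)C(C)(C)O1 (boron of intermediate 5 only)
Why: Sterically controlled iridium-catalysed C–H borylation should occur at C5, the only aromatic C–H without an ortho substituent, and alkaline peroxide oxidation of the boronate gives the phenol without touching the trisubstituted alkene.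

Step 4
Reactants: 6 3,5-bis(methoxymethoxy)-4-(3-methylbut-2-en-1-yl)phenol
Product: 7 3,5-bis(methoxymethoxy)-4-(3-methylbut-2-en-1-yl)phenyl N,N-diethylcarbamate
Conditions: Et2NCOCl, K2CO3, MeCN, reflux
Reagents that add atoms: N,N-diethylcarbamoyl chloride, CCN(CC)C(Cl)=O
Why: O-Carbamoylation of the single free phenol installs a strong directed-metalation group on the oxygen that will become the triflate.

Step 5
Reactants: 7 3,5-bis(methoxymethoxy)-4-(3-methylbut-2-en-1-yl)phenyl N,N-diethylcarbamate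
Product: 9 3,5-bis(methoxymethoxy)-4-(3-methylbut-2-en-1-yl)-2-(trimethylsilyl)phenyl N,N-diethylcarbamate, via aryllithium 8 (not isolated)
Conditions: s-BuLi, TMEDA, THF, −78 °C; TMSCl, −78 °C to rt
Reagents that add atoms: chlorotrimethylsilane, C[Si](C)(C)Cl; sec-butyllithium, [Li]C(C)CC (lithium of intermediate 8 only)
Why: Directed ortho-metalation occurs at the position flanked by the carbamate and an OMOM group (the two ortho positions are equivalent by symmetry), and the silyl chloride quench at −78 °C precedes any anionic Fries rearrangement.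

Step 6
Reactants: 9 3,5-bis(methoxymethoxy)-4-(3-methylbut-2-en-1-yl)-2-(trimethylsilyl)phenyl N,N-diethylcarbamate
Product: 10 3,5-bis(methoxymethoxy)-4-(3-methylbut-2-en-1-yl)-2-(trimethylsilyl)phenol
Conditions: LiAlH4, THF, 0 °C to rt; aq. NaOH work-up
Reagents that add atoms: none
Why: Reductive cleavage of an aryl carbamate by hydride releases the phenoxide while MOM ethers, the alkene and the aryl–silicon bond are inert to LiAlH4.

Step 7
Reactants: 10 3,5-bis(methoxymethoxy)-4-(3-methylbut-2-en-1-yl)-2-(trimethylsilyl)phenol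
Product: 11 3,5-bis(methoxymethoxy)-4-(3-methylbut-2-en-1-yl)-2-(trimethylsilyl)phenyl trifluoromethanesulfonate
Conditions: Tf2O, pyridine, CH2Cl2, 0 °C
Reagents that add atoms: trifluoromethanesulfonic anhydride, O=S(=O)(OS(=O)(=O)C(F)(F)F)C(F)(F)F
Why: O-Sulfonylation of the ortho-silyl phenol gives the o-silylaryl triflate, the standard fluoride-triggered aryne precursor.

Step 8
Reactants: 12 methyl 5-bromo-2,4-dihydroxybenzoate
Product: 14 methyl 5-bromo-2,4-bis(methoxymethoxy)benzoate, via disodium phenoxide 13 (not isolated)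
Conditions: NaH, DMF, 0 °C; MOMCl, 0 °C to rt
Reagents that add atoms: chloromethyl methyl ether, COCCl; sodium hydride, [Na+].[H-] (sodium of intermediate 13 only)
Why: Full deprotonation with NaH makes the hydrogen-bonded 2-OH as well as the 4-OH nucleophilic, so both are converted into MOM ethers (Williamson-type alkylation).

Step 9
Reactants: 14 methyl 5-bromo-2,4-bis(methoxymethoxy)benzoate
Product: 15 methyl 2,4-bis(methoxymethoxy)-5-(3-methylbut-2-en-1-yl)benzoate
Conditions: tributyl(3-methylbut-2-en-1-yl)stannane, Pd(PPh3)4 (5 mol %), DMF, 100 °C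
Reagents that add atoms: tributyl(3-methylbut-2-en-1-yl)stannane, CCCC[Sn](CCCC)(CCCC)CC=C(C)C
Why: Stille coupling of the aryl bromide with the prenylstannane should give the linear prenyl arene, because the η3-prenylpalladium intermediate eliminates at its less substituted terminus.

Step 10
Reactants: 15 methyl 2,4-bis(methoxymethoxy)-5-(3-methylbut-2-en-1-yl)benzoate
Product: 16 3-[2,4-bis(methoxymethoxy)-5-(3-methylbut-2-en-1-yl)phenyl]-N-methoxy-N-methyl-3-oxopropanamide
Conditions: MeC(O)N(OMe)Me (2.3 equiv), LDA (2.4 equiv), THF, −78 °C; then 15, −78 to −20 °C; AcOH quench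
Reagents that add atoms: N-methoxy-N-methylacetamide, CC(=O)N(C)OC
Why: Crossed Claisen condensation of the amide enolate with the methyl ester gives the β-keto amide, whose deprotonation by the second equivalent of enolate drives the reaction and prevents over-addition.

Step 11
Reactants: 16 3-[2,4-bis(methoxymethoxy)-5-(3-methylbut-2-en-1-yl)phenyl]-N-methoxy-N-methyl-3-oxopropanamide
Product: 17 (3S)-3-[2,4-bis(methoxymethoxy)-5-(3-methylbut-2-en-1-yl)phenyl]-3-hydroxy-N-methoxy-N-methylpropanamide
Conditions: RuCl(p-cymene)[(S,S)-TsDPEN] (2 mol %), HCO2H/Et3N (1:1), DMF, 35 °C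
Reagents that add atoms: none
Why: Noyori–Ikariya asymmetric transfer hydrogenation reduces only the aryl ketone, and the (S,S) catalyst should deliver hydride to the face that gives the (S) carbinol, by the aryl/alkyl ketone model (aryl–arene CH/π contact in the six-membered transition state).

Step 12
Reactants: 17 (3S)-3-[2,4-bis(methoxymethoxy)-5-(3-methylbut-2-en-1-yl)phenyl]-3-hydroxy-N-methoxy-N-methylpropanamide; 11 3,5-bis(methoxymethoxy)-4-(3-methylbut-2-en-1-yl)-2-(trimethylsilyl)phenyl trifluoromethanesulfonate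
Product: 21 (2S)-2-[2,4-bis(methoxymethoxy)-5-(3-methylbut-2-en-1-yl)phenyl]-5,7-bis(methoxymethoxy)-6-(3-methylbut-2-en-1-yl)-2,3-dihydro-4H-chromen-4-one, via sodium alkoxide 18 (not isolated), via aryne 19 (not isolated), via hemiaminal alkoxide 20 (not isolated)
Conditions: NaH (1.05 equiv), THF, 0 °C; then 11 (1.3 equiv), tetrabutylammonium difluorotriphenylsilicate (TBAT, 1.6 equiv), THF, 0 °C to rt; AcOH, −20 °C, then pH 7 buffer
Reagents that add atoms: sodium hydride, [Na+].[H-] (sodium of intermediates 18 and 20 only)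
Why: Proposed new method: fluoride removes the silyl group of 11 and triflate leaves, giving the 3-alkoxyaryne 19 (C4a≡C8a of ring A); the secondary alkoxide 18 adds through oxygen to C8a, the aryne carbon remote from the C5 OMOM group, because the σ-withdrawing C5–O bond beside C4a distorts the triple bond and stabilises the developing carbanion at C4a, while C8 on the other side carries only hydrogen. The C4a aryl anion then attacks the Weinreb amide carbonyl in a 6-exo-trig acyl substitution, so ring C is completed in the same operation, and the hemiaminal alkoxide 20 keeps the ketone masked until the acetic acid quench, which shields the flavanone from base-driven ring opening to the chalcone. The closest known reaction types are the aryne annulation of ortho-hydroxy, ortho-amino or ortho-mercapto benzoates to xanthone-type ketones and the formal insertion of arynes into the N–C(O) bond of β-lactams to give 2,3-dihydroquinolin-4-ones; what has not been shown is an aliphatic secondary alkoxide carrying the acyl group on a saturated two-carbon tether. No stereocentre is made: C2 comes from 17 and keeps its (S) configuration because the C2–O bond is never broken, and the hemiaminal centre at C4 is lost on work-up. The step needs regioselectivity (oxygen at C8a and acyl at C4a, which places the prenyl group at C6 and not C8), secured by the C5 alkoxy group, and it needs acylation to outrun protonation of the aryl anion, secured by the proton-free medium (preformed alkoxide, anhydrous fluoride source) and the intramolecular six-membered transition state.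

Step 13
Reactants: 21 (2S)-2-[2,4-bis(methoxymethoxy)-5-(3-methylbut-2-en-1-yl)phenyl]-5,7-bis(methoxymethoxy)-6-(3-methylbut-2-en-1-yl)-2,3-dihydro-4H-chromen-4-one
Product: 22 (2S)-2-[2,4-dihydroxy-5-(3-methylbut-2-en-1-yl)phenyl]-5,7-dihydroxy-6-(3-methylbut-2-en-1-yl)-2,3-dihydro-4H-chromen-4-one
Conditions: aq. HCl (3 M), MeOH, 45 °C, stopped as soon as conversion is complete
Reagents that add atoms: none
Why: Acid-catalysed transacetalisation with methanol removes all four MOM ethers as dimethoxymethane, under conditions short and mild enough to spare the prenyl groups and the C2 stereocentre.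

Compound list
1 | resorcinol (benzene-1,3-diol) | Oc1cccc(O)c1 | starting material
2 | 1,3-bis(methoxymethoxy)benzene | COCOc1cccc(OCOC)c1 | intermediate
3 | [2,6-bis(methoxymethoxy)phenyl]lithium | [Li]c1c(OCOC)cccc1OCOC | intermediate
4 | 1,3-bis(methoxymethoxy)-2-(3-methylbut-2-en-1-yl)benzene | CC(C)=CCc1c(OCOC)cccc1OCOC | intermediate
5 | 2-[3,5-bis(methoxymethoxy)-4-(3-methylbut-2-en-1-yl)phenyl]-4,4,5,5-tetramethyl-1,3,2-dioxaborolane | CC(C)=CCc1c(OCOC)cc(B2OC(C)(C)C(C)(C)O2)cc1OCOC | intermediate
6 | 3,5-bis(methoxymethoxy)-4-(3-methylbut-2-en-1-yl)phenol | CC(C)=CCc1c(OCOC)cc(O)cc1OCOC | intermediate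
7 | 3,5-bis(methoxymethoxy)-4-(3-methylbut-2-en-1-yl)phenyl N,N-diethylcarbamate | CCN(CC)C(=O)Oc1cc(OCOC)c(CC=C(C)C)c(OCOC)c1 | intermediate
8 | {2-[(diethylcarbamoyl)oxy]-4,6-bis(methoxymethoxy)-5-(3-methylbut-2-en-1-yl)phenyl}lithium | CCN(CC)C(=O)Oc1cc(OCOC)c(CC=C(C)C)c(OCOC)c1[Li] | intermediate
9 | 3,5-bis(methoxymethoxy)-4-(3-methylbut-2-en-1-yl)-2-(trimethylsilyl)phenyl N,N-diethylcarbamate | CCN(CC)C(=O)Oc1cc(OCOC)c(CC=C(C)C)c(OCOC)c1[Si](C)(C)C | intermediate
10 | 3,5-bis(methoxymethoxy)-4-(3-methylbut-2-en-1-yl)-2-(trimethylsilyl)phenol | C[Si](C)(C)c1c(O)cc(OCOC)c(CC=C(C)C)c1OCOC | intermediate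
11 | 3,5-bis(methoxymethoxy)-4-(3-methylbut-2-en-1-yl)-2-(trimethylsilyl)phenyl trifluoromethanesulfonate | C[Si](C)(C)c1c(OS(=O)(=O)C(F)(F)F)cc(OCOC)c(CC=C(C)C)c1OCOC | intermediate
12 | methyl 5-bromo-2,4-dihydroxybenzoate | COC(=O)c1cc(Br)c(O)cc1O | starting material
13 | disodium 4-bromo-6-(methoxycarbonyl)benzene-1,3-diolate | COC(=O)c1cc(Br)c([O-])cc1[O-].[Na+].[Na+] | intermediate
14 | methyl 5-bromo-2,4-bis(methoxymethoxy)benzoate | COC(=O)c1cc(Br)c(OCOC)cc1OCOC | intermediate
15 | methyl 2,4-bis(methoxymethoxy)-5-(3-methylbut-2-en-1-yl)benzoate | COC(=O)c1cc(CC=C(C)C)c(OCOC)cc1OCOC | intermediate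
16 | 3-[2,4-bis(methoxymethoxy)-5-(3-methylbut-2-en-1-yl)phenyl]-N-methoxy-N-methyl-3-oxopropanamide | CON(C)C(=O)CC(=O)c1cc(CC=C(C)C)c(OCOC)cc1OCOC | intermediate
17 | (3S)-3-[2,4-bis(methoxymethoxy)-5-(3-methylbut-2-en-1-yl)phenyl]-3-hydroxy-N-methoxy-N-methylpropanamide | CON(C)C(=O)C[C@H](O)c1cc(CC=C(C)C)c(OCOC)cc1OCOC | intermediate
18 | sodium (1S)-1-[2,4-bis(methoxymethoxy)-5-(3-methylbut-2-en-1-yl)phenyl]-3-[methoxy(methyl)amino]-3-oxopropan-1-olate | CON(C)C(=O)C[C@H]([O-])c1cc(CC=C(C)C)c(OCOC)cc1OCOC.[Na+] | intermediate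
19 | 3,5-bis(methoxymethoxy)-4-(3-methylbut-2-en-1-yl)-1,2-didehydrobenzene (aryne) | COCOC1=C(CC=C(C)C)C(OCOC)=CC#C1 | intermediate
20 | sodium (2S)-2-[2,4-bis(methoxymethoxy)-5-(3-methylbut-2-en-1-yl)phenyl]-4-[methoxy(methyl)amino]-5,7-bis(methoxymethoxy)-6-(3-methylbut-2-en-1-yl)-3,4-dihydro-2H-chromen-4-olate (both C4 epimers) | CON(C)C1([O-])C[C@@H](c2cc(CC=C(C)C)c(OCOC)cc2OCOC)Oc2cc(OCOC)c(CC=C(C)C)c(OCOC)c12.[Na+] | intermediate
21 | (2S)-2-[2,4-bis(methoxymethoxy)-5-(3-methylbut-2-en-1-yl)phenyl]-5,7-bis(methoxymethoxy)-6-(3-methylbut-2-en-1-yl)-2,3-dihydro-4H-chromen-4-one | CC(C)=CCc1cc([C@@H]2CC(=O)c3c(cc(OCOC)c(CC=C(C)C)c3OCOC)O2)c(OCOC)cc1OCOC | intermediate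
22 | (2S)-2-[2,4-dihydroxy-5-(3-methylbut-2-en-1-yl)phenyl]-5,7-dihydroxy-6-(3-methylbut-2-en-1-yl)-2,3-dihydro-4H-chromen-4-one | CC(C)=CCc1cc([C@@H]2CC(=O)c3c(cc(O)c(CC=C(C)C)c3O)O2)c(O)cc1O | target

Total step count: 13. Longest linear sequence: 9 steps (steps 1 to 7, then 12 and 13, from resorcinol); the ring B branch is 4 steps before the union.

Steps most likely to fail

Step 12 (proposed new method). The aryl anion at C4a may be protonated before it acylates, the alkoxide may undergo retro-aldol cleavage, or the alkoxide may attack the triflate sulfur instead of the aryne. The fallback uses known chemistry only, sets out from 11 and 15 and returns at 21. Aryne precursor 11 with acetic acid and CsF in THF at 125 °C (known insertion of arynes into the acyl C–O bond of carboxylic acids, same regiochemistry) should give 1-[6-hydroxy-2,4-bis(methoxymethoxy)-3-(3-methylbut-2-en-1-yl)phenyl]ethan-1-one F1. Ester 15 is reduced with DIBAL-H to [2,4-bis(methoxymethoxy)-5-(3-methylbut-2-en-1-yl)phenyl]methanol F2 and oxidised with MnO2 to 2,4-bis(methoxymethoxy)-5-(3-methylbut-2-en-1-yl)benzaldehyde F3. Claisen–Schmidt condensation of F1 with F3 (KOH, EtOH) gives (2E)-3-[2,4-bis(methoxymethoxy)-5-(3-methylbut-2-en-1-yl)phenyl]-1-[6-hydroxy-2,4-bis(methoxymethoxy)-3-(3-methylbut-2-en-1-yl)phenyl]prop-2-en-1-one F4. Its single free phenol closes the ring by oxa-Michael addition (NaOAc, EtOH, reflux) to rac-2-[2,4-bis(methoxymethoxy)-5-(3-methylbut-2-en-1-yl)phenyl]-5,7-bis(methoxymethoxy)-6-(3-methylbut-2-en-1-yl)-2,3-dihydro-4H-chromen-4-one F5, and preparative HPLC on a chiral stationary phase delivers the (2S) enantiomer 21.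

Step 3. Hydroboration or vinylic C–H borylation at the trisubstituted alkene may compete with arene borylation. The fallback sets out from 2 and returns at 6. Iridium-catalysed borylation of alkene-free 2 gives 2-[3,5-bis(methoxymethoxy)phenyl]-4,4,5,5-tetramethyl-1,3,2-dioxaborolane F6, which NaOH/H2O2 oxidises to 3,5-bis(methoxymethoxy)phenol F7. TIPSCl/imidazole gives [3,5-bis(methoxymethoxy)phenoxy]tri(propan-2-yl)silane F8. n-BuLi lithiates between the two OMOM groups to {2,6-bis(methoxymethoxy)-4-[tri(propan-2-yl)silyloxy]phenyl}lithium F9, which with CuBr·SMe2 and prenyl bromide gives [3,5-bis(methoxymethoxy)-4-(3-methylbut-2-en-1-yl)phenoxy]tri(propan-2-yl)silane F10. TBAF in THF then releases phenol 6.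

Step 13. Acid may cyclise a prenyl group onto a neighbouring phenol, add HCl or methanol to the alkenes, or reversibly ionise the benzylic C2–O1 bond with erosion of enantiopurity. The fallback sets out from 21 and returns at 22 by non-protic transprotection. TESOTf with 2,2'-bipyridyl in CH2Cl2 at 0 °C converts the four aryl MOM ethers into silyl ethers, giving (2S)-2-[2,4-bis(triethylsilyloxy)-5-(3-methylbut-2-en-1-yl)phenyl]-5,7-bis(triethylsilyloxy)-6-(3-methylbut-2-en-1-yl)-2,3-dihydro-4H-chromen-4-one F11. Buffered fluoride (HF·pyridine, pyridine, THF, 0 °C) then cleaves it to 22 without Brønsted acid or free base.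

Further compounds
F1 | step 12 | 1-[6-hydroxy-2,4-bis(methoxymethoxy)-3-(3-methylbut-2-en-1-yl)phenyl]ethan-1-one | CC(=O)c1c(O)cc(OCOC)c(CC=C(C)C)c1OCOC
F2 | step 12 | [2,4-bis(methoxymethoxy)-5-(3-methylbut-2-en-1-yl)phenyl]methanol | OCc1cc(CC=C(C)C)c(OCOC)cc1OCOC
F3 | step 12 | 2,4-bis(methoxymethoxy)-5-(3-methylbut-2-en-1-yl)benzaldehyde | O=Cc1cc(CC=C(C)C)c(OCOC)cc1OCOC
F4 | step 12 | (2E)-3-[2,4-bis(methoxymethoxy)-5-(3-methylbut-2-en-1-yl)phenyl]-1-[6-hydroxy-2,4-bis(methoxymethoxy)-3-(3-methylbut-2-en-1-yl)phenyl]prop-2-en-1-one | CC(C)=CCc1cc(/C=C/C(=O)c2c(O)cc(OCOC)c(CC=C(C)C)c2OCOC)c(OCOC)cc1OCOC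
F5 | step 12 | rac-2-[2,4-bis(methoxymethoxy)-5-(3-methylbut-2-en-1-yl)phenyl]-5,7-bis(methoxymethoxy)-6-(3-methylbut-2-en-1-yl)-2,3-dihydro-4H-chromen-4-one | CC(C)=CCc1cc(C2CC(=O)c3c(cc(OCOC)c(CC=C(C)C)c3OCOC)O2)c(OCOC)cc1OCOC
F6 | step 3 | 2-[3,5-bis(methoxymethoxy)phenyl]-4,4,5,5-tetramethyl-1,3,2-dioxaborolane | COCOc1cc(OCOC)cc(B2OC(C)(C)C(C)(C)O2)c1
F7 | step 3 | 3,5-bis(methoxymethoxy)phenol | COCOc1cc(O)cc(OCOC)c1
F8 | step 3 | [3,5-bis(methoxymethoxy)phenoxy]tri(propan-2-yl)silane | COCOc1cc(OCOC)cc(O[Si](C(C)C)(C(C)C)C(C)C)c1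
F9 | step 3 | {2,6-bis(methoxymethoxy)-4-[tri(propan-2-yl)silyloxy]phenyl}lithium | [Li]c1c(OCOC)cc(O[Si](C(C)C)(C(C)C)C(C)C)cc1OCOC
F10 | step 3 | [3,5-bis(methoxymethoxy)-4-(3-methylbut-2-en-1-yl)phenoxy]tri(propan-2-yl)silane | CC(C)=CCc1c(OCOC)cc(O[Si](C(C)C)(C(C)C)C(C)C)cc1OCOC
F11 | step 13 | (2S)-2-[2,4-bis(triethylsilyloxy)-5-(3-methylbut-2-en-1-yl)phenyl]-5,7-bis(triethylsilyloxy)-6-(3-methylbut-2-en-1-yl)-2,3-dihydro-4H-chromen-4-one | CC(C)=CCc1cc([C@@H]2CC(=O)c3c(cc(O[Si](CC)(CC)CC)c(CC=C(C)C)c3O[Si](CC)(CC)CC)O2)c(O[Si](CC)(CC)CC)cc1O[Si](CC)(CC)CC
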